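**Strategy.** CNP0283541.1 is an ampelopsin-B-type core (central benzene ring A, dihydrofuran B, seven-membered ring C) with a second trans-2,3-diaryl dihydrofuran, ring D (O1', C2', C3'), fused to ring A. Ring D is closed last at C2'–C3'. C3' is a diarylmethine, so it is reachable as a donor/donor rhodium carbene from a diaryl ketone hydrazone; C2' is the benzylic, oxygen-activated CH2 of an aryl 2,4-dimethoxybenzyl ether. One enantioselective 1,5 C–H insertion forms the bond, the ring and both stereocentres under catalyst control. The precursor is hydrazone 17 of a ring-A aryl ketone with that ether ortho to it. Ring B is made earlier by the same reaction type with the mirror-image catalyst.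

Key step: step 10

Labels: ring A, central benzene ring; ring B, dihydrofuran O1–C2–C3; ring C, seven-membered ring with C8 (CH bearing the 2,4-dioxygenated aryl group) and C9 (CH2); ring D, dihydrofuran O1'–C2'–C3'; ring E, the 3,5-dioxygenated benzene ring that joins C3 and C8.

Catalyst: the enantiomer of Rh2(PTAD)4 that gives the 3R centre is used in step 4, and the one that gives the 3'S centre in step 10.

Remark: a single chiral catalyst acting on both sites at once would place the C3 and C3' aryl groups on opposite faces of ring A, whereas the target has them on the same face. The two insertions are therefore run separately, and ring C is closed between them so that only ring E can capture the C8 cation.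

**Step 1**
Reactants: 1 1-iodo-3,5-dimethoxybenzene; 2 3,5-dimethoxybenzoyl chloride
Product: 4 (2-hydroxy-6-iodo-4-methoxyphenyl)(3,5-dimethoxyphenyl)methanone, via dimethyl ether ketone 3 (not isolated)
Conditions: SnCl4 (1.5 equiv), CH2Cl2, 0 °C to rt; then BCl3 (2 equiv), −40 to 0 °C, one pot
Reagents that add atoms: none
Why: Friedel–Crafts acylation should take place para to one methoxy group and ortho to iodine rather than between the two methoxy groups, and BCl3 then removes only the methyl group whose oxygen chelates boron together with the new carbonyl group (chelation-controlled ortho-demethylation); the mild Lewis acid SnCl4 is chosen to leave the aryl iodide intact.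

**Step 2**
Reactants: 4 (2-hydroxy-6-iodo-4-methoxyphenyl)(3,5-dimethoxyphenyl)methanone; 5 4-methoxybenzyl chloride
Product: 6 {2-iodo-4-methoxy-6-[(4-methoxyphenyl)methoxy]phenyl}(3,5-dimethoxyphenyl)methanone
Conditions: K2CO3, DMF, 60 °C
Reagents that add atoms: none
Why: Williamson etherification of the only phenol, whose hydrogen bond to the ketone is broken by carbonate in DMF.

**Step 3**
Reactants: 6 {2-iodo-4-methoxy-6-[(4-methoxyphenyl)methoxy]phenyl}(3,5-dimethoxyphenyl)methanone
Product: 7 hydrazone of 6 (E/Z mixture, both isomers give the same diazo compound)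
Conditions: N2H4·H2O (20 equiv), AcOH (cat.), n-BuOH, 110 °C, sealed tube
Reagents that add atoms: hydrazine monohydrate, NN.O
Why: Condensation of hydrazine with the diaryl ketone to the N-unsubstituted hydrazone; the two ortho substituents slow it, hence the excess hydrazine and the high temperature, and the electron-rich aryl iodide has no activation for substitution by hydrazine.

**Step 4**
Reactants: 7 hydrazone of 6
Product: 9 (2S,3R)-3-(3,5-dimethoxyphenyl)-4-iodo-6-methoxy-2-(4-methoxyphenyl)-2,3-dihydro-1-benzofuran (2,3-cis), via diazo compound 8 (not isolated)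
Conditions: MnO2 (10 equiv), CH2Cl2, 0 °C; filtration; Rh2(PTAD)4 (1 mol %, enantiomer that gives 3R), CH2Cl2, −20 °C to rt
Reagents that add atoms: none
Why: MnO2 dehydrogenates the hydrazone to the diaryldiazomethane, and the chiral divalent rhodium carboxylate turns it into a donor/donor carbene that inserts 1,5 into the benzylic C–H bond of the 4-methoxybenzyl ether (intramolecular carbene C–H insertion), setting C3 under catalyst control and C2 cis to it.

**Step 5**
Reactants: 9 cis 4-iodo dihydrobenzofuran; 2 3,5-dimethoxybenzoyl chloride; 10 2,4-dimethoxystyrene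
Product: 11 [(2S,3R)-3-(3,5-dimethoxyphenyl)-4-[(E)-2-(2,4-dimethoxyphenyl)ethenyl]-6-methoxy-2-(4-methoxyphenyl)-2,3-dihydro-1-benzofuran-5-yl](3,5-dimethoxyphenyl)methanone
Conditions: Pd(OAc)2 (10 mol %), P(2-furyl)3 (25 mol %), norbornene (1.5 equiv), Cs2CO3 (3 equiv), toluene, 100 °C
Reagents that add atoms: none
Why: Catellani reaction (ortho-acylation with terminating Heck reaction): zerovalent palladium adds to the C–I bond, norbornene inserts, the only free ortho C–H bond (C5) is palladated, the palladacycle is acylated by 2, norbornene is extruded from the now doubly ortho-substituted arylpalladium species, and Heck coupling with 10 gives the E-stilbene; no stereocentre is touched.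

**Step 6**
Reactants: 11 cis keto stilbene
Product: 13 (2R,3R,8R) tetracyclic ketone (ring A carries, in order, O1, H, OMe, the 3,5-dimethoxybenzoyl group, C9 and C3; ring B is trans with 4-methoxyphenyl at C2; ring C is closed through ring E, which has two OMe groups, to C8 bearing 2,4-dimethoxyphenyl), via trans stilbene 12 (not isolated)
Conditions: TFA (10 equiv), CH2Cl2, 0 °C to rt
Reagents that add atoms: none
Why: TFA protonates the stilbene at the carbon next to ring A to give the cation stabilized by the 2,4-dimethoxyphenyl group, which the ortho carbon of the C3 aryl ring captures (Friedel–Crafts hydroarylation closing the seven-membered ring) with C8 set by the neighbouring centre C3 as in the acid cyclization of ε-viniferin to ampelopsin B; the same medium turns the cis ring B into the more stable trans ring by reversible ionization of the benzylic C2–O1 bond, and the aroyl ring does not compete because its ortho carbons are deactivated by the carbonyl group.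

**Step 7**
Reactants: 13 tetracyclic ketone
Product: 14 phenol (13 with OH in place of the ring-A OMe group)
Conditions: BCl3 (1.5 equiv), CH2Cl2, −78 to 0 °C
Reagents that add atoms: none
Why: Chelation-controlled demethylation: only the ring-A methoxy group is ortho to the ketone and can form the six-membered boron chelate, so the other seven methyl ethers and the trans ring B should remain at low temperature.

**Step 8**
Reactants: 14 phenol; 15 2,4-dimethoxybenzyl alcohol
Product: 16 aryl 2,4-dimethoxybenzyl ether (14 with OCH2(2,4-dimethoxyphenyl) in place of OH)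
Conditions: PPh3, DIAD, THF, 0 °C to rt
Reagents that add atoms: none
Why: Mitsunobu etherification of the acidic ortho-acyl phenol with a primary benzylic alcohol under neutral conditions, which avoids the unstable 2,4-dimethoxybenzyl halide and any acid that would cleave the new ether.

**Step 9**
Reactants: 16 aryl 2,4-dimethoxybenzyl ether
Product: 17 hydrazone of 16 (E/Z mixture)
Conditions: N2H4·H2O (30 equiv), AcOH (cat.), n-BuOH, 110–120 °C, sealed tube
Reagents that add atoms: hydrazine monohydrate, NN.O
Why: Hydrazone formation at the only carbonyl group of the molecule; the ketone has two ortho substituents and needs forcing conditions, under which the hydrazine-buffered medium should leave the acid-labile benzyl ether intact.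

**Step 10**
Reactants: 17 hydrazone of 16
Product: 19 nonamethyl ether of the 2'-epimer of the target (rings A–E as in 13, ring D 2'R,3'S, 2',3'-cis, with 2,4-dimethoxyphenyl at C2' and 3,5-dimethoxyphenyl at C3'), via diazo compound 18 (not isolated)
Conditions: MnO2 (10 equiv), CH2Cl2, 0 °C; filtration; slow addition to Rh2(PTAD)4 (2 mol %, enantiomer that gives 3'S), CH2Cl2, −20 °C to rt
Reagents that add atoms: none
Why: MnO2 dehydrogenates the hydrazone to the diaryldiazomethane 18, from which Rh2(PTAD)4 (divalent rhodium) expels N2 to give a donor/donor rhodium carbene at C3'. The electrophilic carbene carbon takes a hydride from the O1'–CH2 group and the C3'–C2' bond forms in the same event or from a short-lived ion pair, which is the known intramolecular C–H insertion of diaryl carbenes into benzylic ethers that gives 2,3-diaryl-2,3-dihydrobenzofurans. Ring D closes as a five-membered ring in the 1,5-insertion mode through the six-centre array C3'–C(ring A)–C(ring A)–O1'–C2'–H. C3' is set by the chiral carboxylate ligands (catalyst control of the carbene face), and C2' is set relative to C3' by the insertion itself, which gives the 2',3'-cis ring that step 11 corrects. The step needs site selectivity for the ether CH2 over the C8–H and C9–H2 bonds of ring C, secured by the oxygen lone pair and the 2,4-dimethoxyphenyl group, which make this C–H bond the most hydridic, and by the rigid ring C, which holds C8–H away from the carbene. It also needs face selectivity against any bias of the three existing centres, secured by the choice of catalyst enantiomer (the C8 substituent pointing to that face should be only H), while slow addition of 18 keeps azine formation down.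

**Step 11**
Reactants: 19 cis nonamethyl ether
Product: 21 CNP0283541.1, via trans nonamethyl ether 20 (not isolated)
Conditions: BBr3 (20 equiv), CH2Cl2, −78 °C to rt; then MeOH, H2O
Reagents that add atoms: none
Why: BBr3 cleaves the nine aryl methyl ethers (Lewis acid ether cleavage), and under the same acidic conditions the C2'–O1' bond of the cis ring D should ionize reversibly to the 2,4-dioxygenated benzylic cation and close again to the more stable 2',3'-trans ring, while C3, C3' and C8, which carry no leaving group, keep their configuration.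

**Compound list**
1 | 1-iodo-3,5-dimethoxybenzene | COc1cc(I)cc(OC)c1 | starting material
2 | 3,5-dimethoxybenzoyl chloride | COc1cc(cc(OC)c1)C(Cl)=O | starting material
3 | (2-iodo-4,6-dimethoxyphenyl)(3,5-dimethoxyphenyl)methanone | COc1cc(I)c(C(=O)c2cc(OC)cc(OC)c2)c(OC)c1 | intermediate
4 | (2-hydroxy-6-iodo-4-methoxyphenyl)(3,5-dimethoxyphenyl)methanone | COc1cc(O)c(C(=O)c2cc(OC)cc(OC)c2)c(I)c1 | intermediate
5 | 4-methoxybenzyl chloride | COc1ccc(CCl)cc1 | starting material
6 | {2-iodo-4-methoxy-6-[(4-methoxyphenyl)methoxy]phenyl}(3,5-dimethoxyphenyl)methanone | COc1ccc(COc2cc(OC)cc(I)c2C(=O)c2cc(OC)cc(OC)c2)cc1 | intermediate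
7 | hydrazone of 6 | COc1ccc(COc2cc(OC)cc(I)c2C(=NN)c2cc(OC)cc(OC)c2)cc1 | intermediate
8 | diazo compound from 7 | COc1ccc(COc2cc(OC)cc(I)c2C(=[N+]=[N-])c2cc(OC)cc(OC)c2)cc1 | intermediate
9 | (2S,3R)-3-(3,5-dimethoxyphenyl)-4-iodo-6-methoxy-2-(4-methoxyphenyl)-2,3-dihydro-1-benzofuran | COc1ccc([C@H]2Oc3cc(OC)cc(I)c3[C@H]2c2cc(OC)cc(OC)c2)cc1 | intermediate
10 | 2,4-dimethoxystyrene | C=Cc1ccc(OC)cc1OC | starting material
11 | [(2S,3R)-3-(3,5-dimethoxyphenyl)-4-[(E)-2-(2,4-dimethoxyphenyl)ethenyl]-6-methoxy-2-(4-methoxyphenyl)-2,3-dihydro-1-benzofuran-5-yl](3,5-dimethoxyphenyl)methanone | COc1ccc([C@H]2Oc3cc(OC)c(C(=O)c4cc(OC)cc(OC)c4)c(/C=C/c4ccc(OC)cc4OC)c3[C@H]2c2cc(OC)cc(OC)c2)cc1 | intermediate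
12 | (2R,3R) epimer of 11 (trans ring B) | COc1ccc([C@@H]2Oc3cc(OC)c(C(=O)c4cc(OC)cc(OC)c4)c(/C=C/c4ccc(OC)cc4OC)c3[C@H]2c2cc(OC)cc(OC)c2)cc1 | intermediate
13 | (2R,3R,8R) tetracyclic ketone (rings A, B, C, E; ring-A OMe and 3,5-dimethoxybenzoyl group) | COc1ccc([C@@H]2Oc3cc(OC)c(C(=O)c4cc(OC)cc(OC)c4)c4c3[C@H]2c2cc(OC)cc(OC)c2[C@@H](c2ccc(OC)cc2OC)C4)cc1 | intermediate
14 | (2R,3R,8R) tetracyclic keto phenol (ring-A OH ortho to the ketone) | COc1ccc([C@@H]2Oc3cc(O)c(C(=O)c4cc(OC)cc(OC)c4)c4c3[C@H]2c2cc(OC)cc(OC)c2[C@@H](c2ccc(OC)cc2OC)C4)cc1 | intermediate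
15 | 2,4-dimethoxybenzyl alcohol | COc1ccc(CO)c(OC)c1 | starting material
16 | (2R,3R,8R) tetracyclic ketone with ring-A 2,4-dimethoxybenzyl ether | COc1ccc([C@@H]2Oc3cc(OCc4ccc(OC)cc4OC)c(C(=O)c4cc(OC)cc(OC)c4)c4c3[C@H]2c2cc(OC)cc(OC)c2[C@@H](c2ccc(OC)cc2OC)C4)cc1 | intermediate
17 | hydrazone of 16 | COc1ccc([C@@H]2Oc3cc(OCc4ccc(OC)cc4OC)c(C(=NN)c4cc(OC)cc(OC)c4)c4c3[C@H]2c2cc(OC)cc(OC)c2[C@@H](c2ccc(OC)cc2OC)C4)cc1 | intermediate
18 | diazo compound from 17 | COc1ccc([C@@H]2Oc3cc(OCc4ccc(OC)cc4OC)c(C(=[N+]=[N-])c4cc(OC)cc(OC)c4)c4c3[C@H]2c2cc(OC)cc(OC)c2[C@@H](c2ccc(OC)cc2OC)C4)cc1 | intermediate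
19 | nonamethyl ether with cis ring D (2R,3R,8R,2'R,3'S) | COc1ccc([C@@H]2Oc3cc4c(c5c3[C@H]2c2cc(OC)cc(OC)c2[C@@H](c2ccc(OC)cc2OC)C5)[C@H](c2cc(OC)cc(OC)c2)[C@H](c2ccc(OC)cc2OC)O4)cc1 | intermediate
20 | nonamethyl ether with trans ring D (2R,3R,8R,2'S,3'S) | COc1ccc([C@@H]2Oc3cc4c(c5c3[C@H]2c2cc(OC)cc(OC)c2[C@@H](c2ccc(OC)cc2OC)C5)[C@H](c2cc(OC)cc(OC)c2)[C@@H](c2ccc(OC)cc2OC)O4)cc1 | intermediate
21 | CNP0283541.1 | Oc1ccc([C@@H]2Oc3cc4c(c5c3[C@H]2c2cc(O)cc(O)c2[C@@H](c2ccc(O)cc2O)C5)[C@H](c2cc(O)cc(O)c2)[C@@H](c2ccc(O)cc2O)O4)cc1 | target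

**Totals.** Total step count: 11. Longest linear sequence: 11 steps (1 to 21).

**Steps most likely to fail**

Step 5. The palladacycle at C5 sits next to the C6 methoxy group, so its acylation may be slow and give way to premature Heck coupling at C4 or to norbornene-containing by-products. The fallback sets out from 4 and comes back at 13; it brings the ring-A ketone in through a bromide instead of a C–H palladation.
- Bromination of 4 para to the hydroxyl group (NBS, MeCN, 0 °C) should give (3-bromo-6-hydroxy-2-iodo-4-methoxyphenyl)(3,5-dimethoxyphenyl)methanone F1.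
- Etherification with 5 (K2CO3, DMF) gives the 4-methoxybenzyl ether F2, and hydrazine gives the hydrazone F3.
- MnO2 and then Rh2(PTAD)4 (as the single enantiomer that sets 3R) give, through the diazo compound F4, the cis 5-bromo-4-iodo dihydrobenzofuran F5.
- A Heck reaction with 10 at the carbon–iodine bond only (Pd(OAc)2, P(o-tol)3, Et3N, DMF, 90 °C) gives the cis bromo stilbene F6.
- TFA in CH2Cl2 epimerizes C2 (trans bromo stilbene F7, formed in the flask) and closes ring C to the bromo tetracycle F8.
- Bromine–lithium exchange (t-BuLi, THF, −78 °C) gives the aryllithium F9, which is acylated with 2 at −78 °C to give 13.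

Step 10. The carbene may react with poor face selectivity if the existing centres oppose the catalyst, or be lost to azine formation or to insertion at C8–H. The fallback sets out from 16, comes back at 19, and also bypasses step 9.
- Irradiation of 16 (350 nm, benzene) should bring about δ-hydrogen abstraction by the excited ketone from the O–CH2 group and closure of the 1,5-biradical (Norrish–Yang photocyclization of an ortho-benzyloxy benzophenone) to the 3'-hydroxy ring-D compound F11, as a mixture at C2' and C3'.
- Ionic deoxygenation (Et3SiH, BF3·OEt2, CH2Cl2, −78 to −40 °C) of the tertiary diaryl carbinol delivers hydride anti to the C2' aryl group and should give 19 together with its (2'S,3'R) cis diastereomer F12, from which 19 is separated by chromatography.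

Step 9. Condensation at the doubly ortho-substituted ketone may stall, or the forcing conditions may cleave the acid-labile benzyl ether. The fallback sets out from 14 and comes back at 17; it changes the order of events.
- Hydrazine (N2H4·H2O, EtOH, 80 °C) is condensed with the less hindered, hydrogen-bond-activated ortho-hydroxy ketone 14 to give the hydroxy hydrazone F10.
- The phenol of F10 is then alkylated chemoselectively as its caesium salt with commercial 2,4-dimethoxybenzyl chloride (Cs2CO3, DMF, rt) to give 17.

**Further compounds**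
F1 | step 5 | (3-bromo-6-hydroxy-2-iodo-4-methoxyphenyl)(3,5-dimethoxyphenyl)methanone | COc1cc(O)c(C(=O)c2cc(OC)cc(OC)c2)c(I)c1Br
F2 | step 5 | {3-bromo-2-iodo-4-methoxy-6-[(4-methoxyphenyl)methoxy]phenyl}(3,5-dimethoxyphenyl)methanone | COc1ccc(COc2cc(OC)c(Br)c(I)c2C(=O)c2cc(OC)cc(OC)c2)cc1
F3 | step 5 | hydrazone of F2 | COc1ccc(COc2cc(OC)c(Br)c(I)c2C(=NN)c2cc(OC)cc(OC)c2)cc1
F4 | step 5 | diazo compound from F3 | COc1ccc(COc2cc(OC)c(Br)c(I)c2C(=[N+]=[N-])c2cc(OC)cc(OC)c2)cc1
F5 | step 5 | (2S,3R)-5-bromo-3-(3,5-dimethoxyphenyl)-4-iodo-6-methoxy-2-(4-methoxyphenyl)-2,3-dihydro-1-benzofuran | COc1ccc([C@H]2Oc3cc(OC)c(Br)c(I)c3[C@H]2c2cc(OC)cc(OC)c2)cc1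
F6 | step 5 | (2S,3R)-5-bromo-4-[(E)-2-(2,4-dimethoxyphenyl)ethenyl]-3-(3,5-dimethoxyphenyl)-6-methoxy-2-(4-methoxyphenyl)-2,3-dihydro-1-benzofuran | COc1ccc([C@H]2Oc3cc(OC)c(Br)c(/C=C/c4ccc(OC)cc4OC)c3[C@H]2c2cc(OC)cc(OC)c2)cc1
F7 | step 5 | (2R,3R) epimer of F6 | COc1ccc([C@@H]2Oc3cc(OC)c(Br)c(/C=C/c4ccc(OC)cc4OC)c3[C@H]2c2cc(OC)cc(OC)c2)cc1
F8 | step 5 | (2R,3R,8R) bromo tetracycle (13 with Br in place of the aroyl group) | COc1ccc([C@@H]2Oc3cc(OC)c(Br)c4c3[C@H]2c2cc(OC)cc(OC)c2[C@@H](c2ccc(OC)cc2OC)C4)cc1
F9 | step 5 | aryllithium from F8 | COc1ccc([C@@H]2Oc3cc(OC)c([Li])c4c3[C@H]2c2cc(OC)cc(OC)c2[C@@H](c2ccc(OC)cc2OC)C4)cc1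
F10 | step 9 | hydrazone of 14 | COc1ccc([C@@H]2Oc3cc(O)c(C(=NN)c4cc(OC)cc(OC)c4)c4c3[C@H]2c2cc(OC)cc(OC)c2[C@@H](c2ccc(OC)cc2OC)C4)cc1
F11 | step 10 | 3'-hydroxy ring-D compound (mixture at C2' and C3') | COc1ccc([C@@H]2Oc3cc4c(c5c3[C@H]2c2cc(OC)cc(OC)c2[C@@H](c2ccc(OC)cc2OC)C5)C(O)(c2cc(OC)cc(OC)c2)C(c2ccc(OC)cc2OC)O4)cc1
F12 | step 10 | (2'S,3'R) cis diastereomer of 19 | COc1ccc([C@@H]2Oc3cc4c(c5c3[C@H]2c2cc(OC)cc(OC)c2[C@@H](c2ccc(OC)cc2OC)C5)[C@@H](c2cc(OC)cc(OC)c2)[C@@H](c2ccc(OC)cc2OC)O4)cc1
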